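**Retrosynthetic overview**

1. The target comes from its tetrakis-silyl ether 14 by acidic fluoride desilylation. Rings A and B are bought as arenes, and ring C is the only ring formed.
2. Ring C is closed by forming C2–C3: C3 is made a dirhodium carbenoid (from diazo ketone 13) and inserts into a benzylic C–H bond of an aryl benzyl ether, which also sets C2.
3. Enabling feature: C2 is a benzylic carbon bonded to the ring oxygen O1 and to the electron-rich catechol ring B. In the open form it is an O1–CH2–ring B methylene with two enantiotopic, doubly activated C–H bonds lying 1,6 to C3 across the ring A ketone (C3–C4–C4a–C8a–O1–C2).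
4. 13 comes from methyl ketone 11 by diazo transfer, and 11 from phenol 7 and benzyl alcohol 10 by Mitsunobu etherification.
5. The C6 prenyl group of ring A is placed by a Claisen–Cope relay from the O-prenyl ether 4 of bis-silylated 2,4,6-trihydroxyacetophenone.

Key step: step 8

Abbreviation: TBS = tert-butyldimethylsilyl; TBSO = tert-butyldimethylsilyloxy.

Assumption: the sense of induction of Rh2(DOSP)4 in step 8 cannot be assigned with confidence in advance; the catalyst enantiomer that gives (2S)-14 in a test reaction is the one used.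

**Route**

Step 1
Reactants: 1 2,4,6-trihydroxyacetophenone
Product: 2 1-[2,4-bis(TBSO)-6-hydroxyphenyl]ethan-1-one
Conditions: TBSCl (2.2 equiv), imidazole, CH2Cl2/DMF, 0 °C to rt
Reagents that add atoms: tert-butyldimethylsilyl chloride, CC(C)(C)[Si](C)(C)Cl
Why: Selective silyl ether formation should occur at the para OH and one ortho OH, because the last ortho OH is held in a strong hydrogen bond to the acetyl carbonyl.

Step 2
Reactants: 2 1-[2,4-bis(TBSO)-6-hydroxyphenyl]ethan-1-one; 3 3-methylbut-2-en-1-ol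
Product: 4 1-[2,4-bis(TBSO)-6-(3-methylbut-2-en-1-yloxy)phenyl]ethan-1-one
Conditions: PPh3, DIAD, THF, 0 °C to rt
Reagents that add atoms: none
Why: Mitsunobu etherification should alkylate the hydrogen-bonded phenol under neutral conditions that spare the aryl silyl ethers and give the O-prenyl ether without allylic transposition.

Step 3
Reactants: 4 1-[2,4-bis(TBSO)-6-(3-methylbut-2-en-1-yloxy)phenyl]ethan-1-one
Product: 7 1-[2,4-bis(TBSO)-6-hydroxy-3-(3-methylbut-2-en-1-yl)phenyl]ethan-1-one, via ortho-dienone 5 (not isolated), via para-dienone 6 (not isolated)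
Conditions: PhNEt2, 200 °C, sealed tube, argon
Reagents that add atoms: none
Why: In this Claisen–Cope (para-Claisen) rearrangement a [3,3] shift to the free ortho carbon, a Cope [3,3] shift to the para carbon between the two silyloxy groups and tautomerisation should deliver a normal prenyl group to the future C6 and free the phenol that becomes O1.

Step 4
Reactants: 8 3,4-dihydroxybenzaldehyde
Product: 9 3,4-bis(TBSO)benzaldehyde
Conditions: TBSCl (2.4 equiv), imidazole, DMF, rt
Reagents that add atoms: tert-butyldimethylsilyl chloride, CC(C)(C)[Si](C)(C)Cl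
Why: Standard silyl ether formation on both catechol hydroxyls masks ring B with groups that are inert to carbenoids and removable without base.

Step 5
Reactants: 9 3,4-bis(TBSO)benzaldehyde
Product: 10 [3,4-bis(TBSO)phenyl]methanol
Conditions: NaBH4, MeOH/THF, 0 °C
Reagents that add atoms: none
Why: Borohydride reduction of the aldehyde should be fast at 0 °C and leave the aryl silyl ethers intact.

Step 6
Reactants: 7 1-[2,4-bis(TBSO)-6-hydroxy-3-(3-methylbut-2-en-1-yl)phenyl]ethan-1-one; 10 [3,4-bis(TBSO)phenyl]methanol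
Product: 11 1-[6-{[3,4-bis(TBSO)phenyl]methoxy}-2,4-bis(TBSO)-3-(3-methylbut-2-en-1-yl)phenyl]ethan-1-one
Conditions: PPh3, DIAD, THF, 0 °C to rt
Reagents that add atoms: none
Why: Mitsunobu etherification of the acidic ortho-acyl phenol with the primary benzylic alcohol should form the aryl benzyl ether without base, so no silyl group is lost or moved.

Step 7
Reactants: 11 1-[6-{[3,4-bis(TBSO)phenyl]methoxy}-2,4-bis(TBSO)-3-(3-methylbut-2-en-1-yl)phenyl]ethan-1-one
Product: 13 1-[6-{[3,4-bis(TBSO)phenyl]methoxy}-2,4-bis(TBSO)-3-(3-methylbut-2-en-1-yl)phenyl]-2-diazoethan-1-one, via trifluoroacetyl diketone 12 (not isolated)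
Conditions: LiN(SiMe3)2, THF, −78 °C; CF3CO2CH2CF3; aq. HCl work-up; then MsN3, Et3N, H2O (1 equiv), MeCN, rt
Reagents that add atoms: methanesulfonyl azide, CS(=O)(=O)N=[N+]=[N-]
Why: In this detrifluoroacetylative diazo transfer the methyl ketone enolate is acylated by the trifluoroacetate ester to the activated diketone 12, which should accept the diazo group from the sulfonyl azide and lose its trifluoroacetyl group to the sulfonamide.

Step 8
Reactants: 13 1-[6-{[3,4-bis(TBSO)phenyl]methoxy}-2,4-bis(TBSO)-3-(3-methylbut-2-en-1-yl)phenyl]-2-diazoethan-1-one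
Product: 14 (2S)-2-[3,4-bis(TBSO)phenyl]-5,7-bis(TBSO)-6-(3-methylbut-2-en-1-yl)-2,3-dihydro-4H-chromen-4-one
Conditions: Rh2(DOSP)4 (1 mol %, the enantiomer that furnishes 2S), hexanes, 0 °C to rt, slow addition of 13
Reagents that add atoms: none
Why: Rh2(DOSP)4 should expel N2 from 13 to give an electrophilic dirhodium carbenoid at C3, which inserts into one of the two enantiotopic benzylic C–H bonds of the O1–CH2–ring B methylene through a concerted, asynchronous three-centre transition state with hydride-transfer character, forming the C2–C3 bond and the second C3–H bond at once. The closest known reaction type is the chiral dirhodium tetraprolinate-catalysed intramolecular C–H insertion of 2-alkoxyaryl α-diazo ketones into the ether α-C–H bond, which gives 2-substituted chroman-4-ones. Ring C closes as a six-membered ring by 1,6-insertion (carbenoid C3 as atom 1, then C4, C4a, C8a, O1, and C2 as atom 6). The C2 stereocentre is under catalyst control: the chiral prolinate ligands on the dirhodium core differentiate the two enantiotopic hydrogens of the achiral substrate. The step needs insertion to win over oxonium ylide formation at O1 with [1,2]-benzyl shift, over reaction at the flanking 5-oxygen and over attack on the prenyl alkene; the C2–H bonds are doubly activated (lone pair of O1, electron-rich ring B), O1 is a weakly basic aryl ether oxygen conjugated to the ortho acyl group, the 5-oxygen is buried under a silyl group that offers no activated C–H bond, and the prenyl group sits meta to the acyl carbon so that no unstrained ring can form to it. Slow addition keeps the diazo ketone dilute and should suppress carbene dimerisation and intermolecular cyclopropanation.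

Step 9
Reactants: 14 (2S)-2-[3,4-bis(TBSO)phenyl]-5,7-bis(TBSO)-6-(3-methylbut-2-en-1-yl)-2,3-dihydro-4H-chromen-4-one
Product: 15 (2S)-2-(3,4-dihydroxyphenyl)-5,7-dihydroxy-6-(3-methylbut-2-en-1-yl)-2,3-dihydro-4H-chromen-4-one
Conditions: HF·pyridine, pyridine, THF, 0 °C to rt
Reagents that add atoms: none
Why: Fluoride-mediated cleavage of the four aryl silyl ethers under mildly acidic conditions should free the phenols without the base-induced opening of ring C that would scramble C2, and without acid strong enough to cyclise the prenyl group onto a neighbouring phenol.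

**Compound list**

1 | 2,4,6-trihydroxyacetophenone | CC(=O)c1c(O)cc(O)cc1O | starting material
2 | 1-[2,4-bis(tert-butyldimethylsilyloxy)-6-hydroxyphenyl]ethan-1-one | CC(=O)c1c(O)cc(O[Si](C)(C)C(C)(C)C)cc1O[Si](C)(C)C(C)(C)C | intermediate
3 | 3-methylbut-2-en-1-ol | CC(C)=CCO | starting material
4 | 1-[2,4-bis(tert-butyldimethylsilyloxy)-6-(3-methylbut-2-en-1-yloxy)phenyl]ethan-1-one | CC(=O)c1c(OCC=C(C)C)cc(O[Si](C)(C)C(C)(C)C)cc1O[Si](C)(C)C(C)(C)C | intermediate
5 | ortho-dienone, 2-acetyl-3,5-bis(tert-butyldimethylsilyloxy)-6-(2-methylbut-3-en-2-yl)cyclohexa-2,4-dien-1-one (racemic, not isolated) | CC(=O)C1=C(O[Si](C)(C)C(C)(C)C)C=C(O[Si](C)(C)C(C)(C)C)C(C(C)(C)C=C)C1=O | intermediate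
6 | para-dienone, 2-acetyl-3,5-bis(tert-butyldimethylsilyloxy)-4-(3-methylbut-2-en-1-yl)cyclohexa-2,5-dien-1-one (racemic, not isolated) | CC(=O)C1=C(O[Si](C)(C)C(C)(C)C)C(CC=C(C)C)C(O[Si](C)(C)C(C)(C)C)=CC1=O | intermediate
7 | 1-[2,4-bis(tert-butyldimethylsilyloxy)-6-hydroxy-3-(3-methylbut-2-en-1-yl)phenyl]ethan-1-one | CC(=O)c1c(O)cc(O[Si](C)(C)C(C)(C)C)c(CC=C(C)C)c1O[Si](C)(C)C(C)(C)C | intermediate
8 | 3,4-dihydroxybenzaldehyde | O=Cc1ccc(O)c(O)c1 | starting material
9 | 3,4-bis(tert-butyldimethylsilyloxy)benzaldehyde | O=Cc1ccc(O[Si](C)(C)C(C)(C)C)c(O[Si](C)(C)C(C)(C)C)c1 | intermediate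
10 | [3,4-bis(tert-butyldimethylsilyloxy)phenyl]methanol | OCc1ccc(O[Si](C)(C)C(C)(C)C)c(O[Si](C)(C)C(C)(C)C)c1 | intermediate
11 | 1-[6-{[3,4-bis(tert-butyldimethylsilyloxy)phenyl]methoxy}-2,4-bis(tert-butyldimethylsilyloxy)-3-(3-methylbut-2-en-1-yl)phenyl]ethan-1-one | CC(=O)c1c(OCc2ccc(O[Si](C)(C)C(C)(C)C)c(O[Si](C)(C)C(C)(C)C)c2)cc(O[Si](C)(C)C(C)(C)C)c(CC=C(C)C)c1O[Si](C)(C)C(C)(C)C | intermediate
12 | 1-[6-{[3,4-bis(tert-butyldimethylsilyloxy)phenyl]methoxy}-2,4-bis(tert-butyldimethylsilyloxy)-3-(3-methylbut-2-en-1-yl)phenyl]-4,4,4-trifluorobutane-1,3-dione (not isolated) | O=C(CC(=O)C(F)(F)F)c1c(OCc2ccc(O[Si](C)(C)C(C)(C)C)c(O[Si](C)(C)C(C)(C)C)c2)cc(O[Si](C)(C)C(C)(C)C)c(CC=C(C)C)c1O[Si](C)(C)C(C)(C)C | intermediate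
13 | 1-[6-{[3,4-bis(tert-butyldimethylsilyloxy)phenyl]methoxy}-2,4-bis(tert-butyldimethylsilyloxy)-3-(3-methylbut-2-en-1-yl)phenyl]-2-diazoethan-1-one | [N-]=[N+]=CC(=O)c1c(OCc2ccc(O[Si](C)(C)C(C)(C)C)c(O[Si](C)(C)C(C)(C)C)c2)cc(O[Si](C)(C)C(C)(C)C)c(CC=C(C)C)c1O[Si](C)(C)C(C)(C)C | intermediate
14 | (2S)-2-[3,4-bis(tert-butyldimethylsilyloxy)phenyl]-5,7-bis(tert-butyldimethylsilyloxy)-6-(3-methylbut-2-en-1-yl)-2,3-dihydro-4H-chromen-4-one | CC(C)=CCc1c(O[Si](C)(C)C(C)(C)C)cc2c(c1O[Si](C)(C)C(C)(C)C)C(=O)C[C@@H](c1ccc(O[Si](C)(C)C(C)(C)C)c(O[Si](C)(C)C(C)(C)C)c1)O2 | intermediate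
15 | (2S)-2-(3,4-dihydroxyphenyl)-5,7-dihydroxy-6-(3-methylbut-2-en-1-yl)-2,3-dihydro-4H-chromen-4-one | CC(C)=CCc1c(O)cc2c(c1O)C(=O)C[C@@H](c1ccc(O)c(O)c1)O2 | target

**Step count**

Total step count: 9. Longest linear sequence: 7 steps (steps 1, 2, 3, 6, 7, 8, 9); steps 4 and 5 prepare the ring B fragment.

**Steps most likely to fail, with fallbacks**

Step 8. The carbenoid may be diverted to oxonium ylide formation at O1 followed by [1,2]-benzyl migration, or the insertion may discriminate the two enantiotopic hydrogens poorly. The fallback builds ring C first and sets C2 by asymmetric conjugate arylation. It sets out from 7: condensation with N,N-dimethylformamide dimethyl acetal (toluene, 80 °C) should give the enaminone F1, and mild acid (pyridinium p-toluenesulfonate, CH2Cl2, 40 °C) should close it with loss of dimethylamine to 5,7-bis(TBSO)-6-prenylchromen-4-one F2. In parallel, commercial 4-bromobenzene-1,2-diol is silylated (TBSCl, imidazole, DMF) to 4-bromo-1,2-bis(TBSO)benzene F3, which is converted by n-BuLi, then B(OiPr)3 (THF, −78 °C) and dilute HCl work-up into [3,4-bis(TBSO)phenyl]boronic acid F4. Enantioselective conjugate addition of F4 to F2 with Pd(OCOCF3)2 and a tert-butyl-pyridinooxazoline ligand (the enantiomer that delivers 2S), NH4PF6, H2O, ClCH2CH2Cl, 60 °C, a known route to flavanones from chromones, should give 14, where the fallback comes back to the route.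

Step 3. The relay may stop at the ortho stage by enolisation of dienone 5 (giving a reverse-prenyl phenol), or silyl groups may be lost or exchanged at 200 °C. The fallback installs the prenyl group by direct C-alkylation and sorts the phenols by hindrance. It sets out from 1: prenyl bromide with DBU in THF at rt should give 1-[2,4,6-trihydroxy-3-prenylphenyl]ethanone F5. One equivalent of TBSCl with imidazole at 0 °C should silylate only the para OH, which is not hydrogen bonded, to give the mono-silyl ether F6. Mitsunobu etherification with 10 (PPh3, DIAD, THF) should take the less hindered ortho OH, the one with a hydrogen neighbour, to give the benzyl ether F7. TBSOTf with 2,6-lutidine in CH2Cl2 should then silylate the remaining OH between acetyl and prenyl to give 11, where the fallback comes back to the route.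

Step 7. Under LiN(SiMe3)2 the ortho silyl group may migrate from the aryl oxygen to the enolate oxygen, or trifluoroacetylation of the hindered ketone may stay incomplete. The fallback avoids the lithium enolate and makes the diazo group by substitution and elimination. It sets out from 11: soft enolisation (TMSOTf, Et3N, CH2Cl2, 0 °C) should give the trimethylsilyl enol ether F8. NBS in THF at −78 °C should give the α-bromo ketone F9. N,N'-ditosylhydrazine with DBU in THF at 0 °C should alkylate on nitrogen and eliminate two sulfinates to give 13, where the fallback comes back to the route.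

**Further compounds**

F1 | step 8 | (2E)-1-[2,4-bis(tert-butyldimethylsilyloxy)-6-hydroxy-3-(3-methylbut-2-en-1-yl)phenyl]-3-(dimethylamino)prop-2-en-1-one | CN(C)/C=C/C(=O)c1c(O)cc(O[Si](C)(C)C(C)(C)C)c(CC=C(C)C)c1O[Si](C)(C)C(C)(C)C
F2 | step 8 | 5,7-bis(tert-butyldimethylsilyloxy)-6-(3-methylbut-2-en-1-yl)-4H-chromen-4-one | CC(C)=CCc1c(O[Si](C)(C)C(C)(C)C)cc2occc(=O)c2c1O[Si](C)(C)C(C)(C)C
F3 | step 8 | 4-bromo-1,2-bis(tert-butyldimethylsilyloxy)benzene | CC(C)(C)[Si](C)(C)Oc1ccc(Br)cc1O[Si](C)(C)C(C)(C)C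
F4 | step 8 | [3,4-bis(tert-butyldimethylsilyloxy)phenyl]boronic acid | OB(O)c1ccc(O[Si](C)(C)C(C)(C)C)c(O[Si](C)(C)C(C)(C)C)c1
F5 | step 3 | 1-[2,4,6-trihydroxy-3-(3-methylbut-2-en-1-yl)phenyl]ethan-1-one | CC(=O)c1c(O)cc(O)c(CC=C(C)C)c1O
F6 | step 3 | 1-[4-(tert-butyldimethylsilyloxy)-2,6-dihydroxy-3-(3-methylbut-2-en-1-yl)phenyl]ethan-1-one | CC(=O)c1c(O)cc(O[Si](C)(C)C(C)(C)C)c(CC=C(C)C)c1O
F7 | step 3 | 1-[6-{[3,4-bis(tert-butyldimethylsilyloxy)phenyl]methoxy}-4-(tert-butyldimethylsilyloxy)-2-hydroxy-3-(3-methylbut-2-en-1-yl)phenyl]ethan-1-one | CC(=O)c1c(OCc2ccc(O[Si](C)(C)C(C)(C)C)c(O[Si](C)(C)C(C)(C)C)c2)cc(O[Si](C)(C)C(C)(C)C)c(CC=C(C)C)c1O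
F8 | step 7 | {1-[6-{[3,4-bis(tert-butyldimethylsilyloxy)phenyl]methoxy}-2,4-bis(tert-butyldimethylsilyloxy)-3-(3-methylbut-2-en-1-yl)phenyl]ethenyloxy}trimethylsilane | C=C(O[Si](C)(C)C)c1c(OCc2ccc(O[Si](C)(C)C(C)(C)C)c(O[Si](C)(C)C(C)(C)C)c2)cc(O[Si](C)(C)C(C)(C)C)c(CC=C(C)C)c1O[Si](C)(C)C(C)(C)C
F9 | step 7 | 1-[6-{[3,4-bis(tert-butyldimethylsilyloxy)phenyl]methoxy}-2,4-bis(tert-butyldimethylsilyloxy)-3-(3-methylbut-2-en-1-yl)phenyl]-2-bromoethan-1-one | BrCC(=O)c1c(OCc2ccc(O[Si](C)(C)C(C)(C)C)c(O[Si](C)(C)C(C)(C)C)c2)cc(O[Si](C)(C)C(C)(C)C)c(CC=C(C)C)c1O[Si](C)(C)C(C)(C)C
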